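The numbers in the tables come from a simulation for an exercise; noise was put on by code.

| flask | X | E | time |
|---|---|---|---|
| ochre | 50.0 mM | 100 mM |  |
| teal | 50.0 mM | 150 mM |  |
| red | 100 mM | 100 mM |  |
| violet | 50.0 mM | 100 mM | 32 min |

- ochre run (time / min: [L] / mM): 1.2: 11.1; 2.3: 19.5; 3.5: 24.6; 4.6: 30.1; 5.8: 32.2; 6.9: 36.1; 8.1: 37.8
- teal run (time / min: [L] / mM): 1.2: 14.7; 2.3: 24.5; 3.5: 31.5; 4.6: 36.1; 5.8: 38.8; 6.9: 42.2; 8.1: 42.9
- red run (time / min: [L] / mM): 1.2: 18.6; 2.3: 30.3; 3.5: 40.6; 4.6: 46.7; 5.8: 53.1; 6.9: 56.6; 8.1: 61.2

(scatter of a reading: 0.4 mM)

- Overall: X + E -> L.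
- Constant volume, constant temperature.
- The analysis sees a species whether free or bound.
- "The second partner" is E.
- An order is taken over about fifteen percent of the charge, up and down.

- how the opening rate goes with [E] round the charge of the ochre run: the exponent of the rate at two percent of X gone to L
- how the opening rate goes with [X] round the charge of the ochre run: the exponent of the rate at two percent of X gone to L (one fixed amount of L, the same in the runs compared)
- L in the violet run at 32 min, as a share of the X charged

The ochre flask and the teal flask both start with 50.0 mM of X, the limiting reagent, and differ in E, 100 mM against 150 mM.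

| Flask | E charged | L at first reading | L at last reading |
|---|---|---|---|
| ochre | 100 mM | 11.1 mM | 37.8 mM |
| teal | 150 mM | 14.7 mM | 42.9 mM |

At 8.1 min the teal reading stands above the ochre reading, and the teal product of charges, X times E, is larger by a factor of 1.50. The first readings, at 1.2 min, stand in a ratio of 1.32, which, taken as a ratio of rates, gives a rough exponent of 0.693 in E. The same reading of the red flask against ochre gives a rough 0.745 in X.

Ochre's last reading gives 2.31 L mol⁻¹ min⁻¹: this is k, the pace constant, the rate of forming L divided by the product of the X and E outside L. Ochre's reading at 3.5 min gives 2.26 L mol⁻¹ min⁻¹, while teal's last reading gives 1.99 L mol⁻¹ min⁻¹, so the value from ochre is the one to carry to a flask of ochre's charge. Those ochre readings stop at 8.1 min, with 75.6 % of X turned, so freezing k beyond them is an assumption. Violet has ochre's charge, and this reckoning, with k frozen over 32 min, leaves 0.628 mM of X outside L, which puts L at 98.7 % of the X charged.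

The forecast, a little lower on violet than this reckoning, gives 0.7 in E, 0.8 in X and 98 %, on the ground that “Within each run k stays flat”.

    X + E ⇌ L (4.500 L mol⁻¹ min⁻¹, 0.01848 min⁻¹)
    X + E ⇌ XE, settled at all times (4.840 L mol⁻¹)
    2 X ⇌ X2, settled at all times (7.140 L mol⁻¹)

The violet flask gives 90.8 % at 32 min, with exponents 0.83 in E and 0.76 in X. Its X outside L, free or bound, is 4.61 mM, against the 0.628 mM reckoned. On that composition, frozen k reckons a forward rate of 0.581 mM min⁻¹, while the back step of the scheme returns 0.839 mM min⁻¹. In the red flask, with X and E charged equally, the reciprocal of k times the charge puts the half-time at 4.33 min, and the reading is 5.14 min.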